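The route rests on cutting the unfunctionalised C5–C6 methylene–methylene bond at the centre of the nonanone tether (C1 = ketone carbon on the 2,6-dimethoxyphenyl ring, C9 = benzylic carbon on the 4-hydroxyphenyl ring). With four CH2 groups on either side (C2–C5 and C6–C9), each half maps onto an ω-aryl carboxylic acid. One nickel-electrocatalytic doubly decarboxylative coupling expels two CO2 and forges this sp3–sp3 bond at the final oxidation level, leaving ketone and free phenol untouched. Its precursors are the N-hydroxyphthalimide esters of 6-(2,6-dimethoxyphenyl)-6-oxohexanoic acid and 5-(4-hydroxyphenyl)pentanoic acid.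

Key step: step 5

Remark: the target has no stereocentre and no stereogenic double bond, so it is achiral and no stereocontrol is needed; 5-(4-hydroxyphenyl)pentanoic acid is taken as a purchasable starting material.

Step 1
Reactants: 1 1,3-dimethoxybenzene; 2 ε-caprolactone (oxepan-2-one)
Product: 4 1-(2,6-dimethoxyphenyl)-6-hydroxyhexan-1-one, via 2,6-dimethoxyphenyllithium 3 (not isolated)
Conditions: n-BuLi (1.05 equiv), THF, 0 °C → rt; then cannulated into 2 (1.3 equiv), THF, −78 °C; 1 M HCl quench
Reagents that add atoms: none
Why: Directed ortho-metalation puts lithium on C2 between the two methoxy groups, and acyl substitution of the aryllithium on the lactone (inverse addition at −78 °C) should open the ring to the ω-hydroxy ketone, whose doubly ortho-substituted carbonyl resists a second addition.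

Step 2
Reactants: 4 1-(2,6-dimethoxyphenyl)-6-hydroxyhexan-1-one
Product: 6 6-(2,6-dimethoxyphenyl)-6-oxohexanoic acid, via 6-(2,6-dimethoxyphenyl)-6-oxohexanal 5 (not isolated)
Conditions: TEMPO (0.2 equiv), PhI(OAc)2 (2.2 equiv), MeCN/H2O 1:1, rt
Reagents that add atoms: water, O
Why: TEMPO/PhI(OAc)2 oxidation (Epp–Widlanski conditions) should take the primary alcohol through the aldehyde and its hydrate to the acid without touching the ketone or the dimethoxyarene.

Step 3
Reactants: 6 6-(2,6-dimethoxyphenyl)-6-oxohexanoic acid; 7 N-hydroxyphthalimide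
Product: 8 1,3-dioxoisoindolin-2-yl 6-(2,6-dimethoxyphenyl)-6-oxohexanoate
Conditions: DIC (1.1 equiv), DMAP (0.1 equiv), CH2Cl2, rt
Reagents that add atoms: N-hydroxyphthalimide (7), O=C1c2ccccc2C(=O)N1O
Why: Carbodiimide (Steglich-type) esterification of the acid with N-hydroxyphthalimide should give the redox-active ester, since no competing nucleophile is present.

Step 4
Reactants: 9 5-(4-hydroxyphenyl)pentanoic acid; 7 N-hydroxyphthalimide
Product: 10 1,3-dioxoisoindolin-2-yl 5-(4-hydroxyphenyl)pentanoate
Conditions: DIC (1.05 equiv), THF, 0 °C → rt, no DMAP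
Reagents that add atoms: N-hydroxyphthalimide (7), O=C1c2ccccc2C(=O)N1O
Why: Carbodiimide activation without an acyl-transfer catalyst should acylate the far more acidic and nucleophilic N–OH of N-hydroxyphthalimide in preference to the phenol, as in the preparation of active esters of unprotected hydroxyphenyl-alkanoic acids.

Step 5
Reactants: 8 1,3-dioxoisoindolin-2-yl 6-(2,6-dimethoxyphenyl)-6-oxohexanoate; 10 1,3-dioxoisoindolin-2-yl 5-(4-hydroxyphenyl)pentanoate (3 equiv)
Product: 11 1-(2,6-dimethoxyphenyl)-9-(4-hydroxyphenyl)nonan-1-one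
Conditions: NiCl2·6H2O (20 mol%), 2,2′:6′,2″-terpyridine (20 mol%), AgNO3 (0.3 equiv), DMF, undivided cell, Mg(+)/RVC(−), constant current, rt; 1 M HCl work-up
Reagents that add atoms: none
Why: Each N-acyloxyphthalimide accepts one electron from the cathodically generated low-valent terpyridine–nickel species (or the silver-modified cathode) and fragments with loss of CO2 and phthalimide anion to a primary alkyl radical (5-aryl-5-oxopentyl from 8, 4-(4-hydroxyphenyl)butyl from 10); the two radicals are captured in turn by nickel to give a dialkyl-Ni(III) that reductively eliminates the C5–C6 CH2–CH2 bond. The closest known reaction type is the nickel-electrocatalytic doubly decarboxylative Csp3–Csp3 coupling of two redox-active esters, which is established for primary–primary pairs. No ring is closed and no stereocentre is created, so no stereocontrol element is needed. The selectivity required is cross- over homo-coupling, which is only statistical for two primary radicals and is therefore biased by using the one-step ester 10 in threefold excess; the two homodimers (a bisphenol and a diketone) differ in polarity from the monophenol 11 and should be separable by chromatography. Chemoselectivity rests on the mild potential of the nickel/ester couple: the aryl ketone, twisted out of conjugation by its two ortho-methoxy groups, and the anisole and phenol rings lie well outside this window, and the medium contains no basic organometallic that the phenolic O–H would quench.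

Compound list
1 | 1,3-dimethoxybenzene | COc1cccc(OC)c1 | starting material
2 | ε-caprolactone (oxepan-2-one) | O=C1CCCCCO1 | starting material
3 | 2,6-dimethoxyphenyllithium | [Li]c1c(OC)cccc1OC | intermediate (not isolated)
4 | 1-(2,6-dimethoxyphenyl)-6-hydroxyhexan-1-one | COc1cccc(OC)c1C(=O)CCCCCO | intermediate
5 | 6-(2,6-dimethoxyphenyl)-6-oxohexanal | COc1cccc(OC)c1C(=O)CCCCC=O | intermediate (not isolated)
6 | 6-(2,6-dimethoxyphenyl)-6-oxohexanoic acid | COc1cccc(OC)c1C(=O)CCCCC(=O)O | intermediate
7 | N-hydroxyphthalimide | O=C1c2ccccc2C(=O)N1O | starting material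
8 | 1,3-dioxoisoindolin-2-yl 6-(2,6-dimethoxyphenyl)-6-oxohexanoate | COc1cccc(OC)c1C(=O)CCCCC(=O)ON1C(=O)c2ccccc2C1=O | intermediate
9 | 5-(4-hydroxyphenyl)pentanoic acid | O=C(O)CCCCc1ccc(O)cc1 | starting material
10 | 1,3-dioxoisoindolin-2-yl 5-(4-hydroxyphenyl)pentanoate | O=C(CCCCc1ccc(O)cc1)ON1C(=O)c2ccccc2C1=O | intermediate
11 | 1-(2,6-dimethoxyphenyl)-9-(4-hydroxyphenyl)nonan-1-one | COc1cccc(OC)c1C(=O)CCCCCCCCc1ccc(O)cc1 | target

Total step count: 5
Longest linear sequence: 4 (steps 1, 2, 3, 5)

Steps most likely to fail

1. Step 5. The two primary radicals may partition mainly into homodimers, or be reduced to the alkanes before the second capture, a path the phenolic O–H could feed; acyl transfer from an ester to a phenoxide would consume 10. The fallback builds the same C5–C6 link by Wittig olefination and hydrogenation. It sets out from 3 (made from 1 as in step 1) and comes back at 11. Addition of 3 to δ-valerolactone (THF, −78 °C) should give 1-(2,6-dimethoxyphenyl)-5-hydroxypentan-1-one F1, and Dess–Martin oxidation (CH2Cl2, rt) would give 5-(2,6-dimethoxyphenyl)-5-oxopentanal F2. In parallel, purchased 4-(4-methoxyphenyl)butan-1-ol in refluxing 48% HBr should give 4-(4-bromobutyl)phenol F3 by ether cleavage and bromination. PPh3 (MeCN, reflux) would convert it into [4-(4-hydroxyphenyl)butyl]triphenylphosphonium bromide F4. NaHMDS (2.2 equiv, THF, −78 °C) would give the phenolate ylide sodium 4-[4-(triphenyl-λ5-phosphanylidene)butyl]phenolate F5 (not isolated). This should condense with the aldehyde of F2, not with its hindered ketone, to give (Z)-1-(2,6-dimethoxyphenyl)-9-(4-hydroxyphenyl)non-5-en-1-one F6. Hydrogenation (H2, Pd/C, EtOAc, rt) would then give 11.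

2. Step 4. The activated acid may acylate the phenolic hydroxyl of a second molecule, leading to oligoesters instead of the N-hydroxyphthalimide ester. The fallback masks the phenol. It sets out from 9 and comes back at 11. Bis-silylation (TBSCl, imidazole, DMF) should give tert-butyldimethylsilyl 5-{4-[(tert-butyldimethylsilyl)oxy]phenyl}pentanoate F7. Selective cleavage of the silyl ester (K2CO3, MeOH/THF/H2O) would give 5-{4-[(tert-butyldimethylsilyl)oxy]phenyl}pentanoic acid F8. Esterification with 7 (DIC, DMAP, CH2Cl2) would give 1,3-dioxoisoindolin-2-yl 5-{4-[(tert-butyldimethylsilyl)oxy]phenyl}pentanoate F9. Coupling of F9 with 8 under the step 5 conditions should give 9-{4-[(tert-butyldimethylsilyl)oxy]phenyl}-1-(2,6-dimethoxyphenyl)nonan-1-one F10, and TBAF (THF, 0 °C) would release 11.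

3. Step 1. The aryllithium may add a second time to the liberated ketone or may enolise the lactone instead of adding to it. The fallback installs the chain at the acid oxidation level by acylation of a softer organometallic. It sets out from 3 and comes back at 6, so it replaces steps 1 and 2. Transmetalation with ZnCl2 (THF, −78 °C → rt) should give (2,6-dimethoxyphenyl)zinc chloride F11. Pd(PPh3)4-catalysed Negishi acylation with purchased methyl 6-chloro-6-oxohexanoate would give methyl 6-(2,6-dimethoxyphenyl)-6-oxohexanoate F12. Saponification (LiOH, THF/H2O, then HCl) would give 6.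

Further compounds
F1 | step 5 | 1-(2,6-dimethoxyphenyl)-5-hydroxypentan-1-one | COc1cccc(OC)c1C(=O)CCCCO
F2 | step 5 | 5-(2,6-dimethoxyphenyl)-5-oxopentanal | COc1cccc(OC)c1C(=O)CCCC=O
F3 | step 5 | 4-(4-bromobutyl)phenol | Oc1ccc(CCCCBr)cc1
F4 | step 5 | [4-(4-hydroxyphenyl)butyl]triphenylphosphonium bromide | Oc1ccc(CCCC[P+](c2ccccc2)(c2ccccc2)c2ccccc2)cc1.[Br-]
F5 | step 5 | sodium 4-[4-(triphenyl-λ5-phosphanylidene)butyl]phenolate | [Na+].[O-]c1ccc(CCCC=P(c2ccccc2)(c2ccccc2)c2ccccc2)cc1
F6 | step 5 | (Z)-1-(2,6-dimethoxyphenyl)-9-(4-hydroxyphenyl)non-5-en-1-one | COc1cccc(OC)c1C(=O)CCC/C=C\CCCc1ccc(O)cc1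
F7 | step 4 | tert-butyldimethylsilyl 5-{4-[(tert-butyldimethylsilyl)oxy]phenyl}pentanoate | CC(C)(C)[Si](C)(C)OC(=O)CCCCc1ccc(O[Si](C)(C)C(C)(C)C)cc1
F8 | step 4 | 5-{4-[(tert-butyldimethylsilyl)oxy]phenyl}pentanoic acid | CC(C)(C)[Si](C)(C)Oc1ccc(CCCCC(=O)O)cc1
F9 | step 4 | 1,3-dioxoisoindolin-2-yl 5-{4-[(tert-butyldimethylsilyl)oxy]phenyl}pentanoate | CC(C)(C)[Si](C)(C)Oc1ccc(CCCCC(=O)ON2C(=O)c3ccccc3C2=O)cc1
F10 | step 4 | 9-{4-[(tert-butyldimethylsilyl)oxy]phenyl}-1-(2,6-dimethoxyphenyl)nonan-1-one | COc1cccc(OC)c1C(=O)CCCCCCCCc1ccc(O[Si](C)(C)C(C)(C)C)cc1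
F11 | step 1 | (2,6-dimethoxyphenyl)zinc chloride | COc1cccc(OC)c1[Zn]Cl
F12 | step 1 | methyl 6-(2,6-dimethoxyphenyl)-6-oxohexanoate | COC(=O)CCCCC(=O)c1c(OC)cccc1OC
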